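## Retrosynthetic overview

- The N–O bond, the C2–Br bond and the C3–CH2N bond are removed in that order (amine oxidation, bromination of the ammonium salt, Mannich reaction). This leads back to 5,6-dibromo-1-methylindole.
- Feature used: in the benzo ring, the edge C4–C5(Br)–C6(Br)–C7 reads the same from either end and meets the pyrrole ring only at C3a and C7a. Cutting C3a–C4 and C7–C7a therefore releases 1-methylpyrrole and one symmetric C4 unit at the oxidation level of 2,3-dibromosuccinaldehyde.
- That unit is used as its cyclic bis-acetal, 3,4-dibromo-2,5-dimethoxytetrahydrofuran, made by adding bromine to 2,5-dimethoxy-2,5-dihydrofuran.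
- Ring order: the pyrrole ring is bought. The six-membered carbocycle is the only ring built (step 2), and the tetrahydrofuran ring of the acetal is consumed in the same step.

Key step: step 2

Remark: the target has no stereocentre, because the oxidised nitrogen carries two identical methyl groups. It is achiral and needs no enantiocontrol.

## Route

Step 1
Reactants: 1 2,5-dimethoxy-2,5-dihydrofuran; 2 bromine
Product: 3 3,4-dibromo-2,5-dimethoxytetrahydrofuran (3,4-trans; diastereomer mixture at C2/C5)
Conditions: Br2 (1.0 equiv), CH2Cl2, −40 → 0 °C, dark; aq. Na2S2O3/NaHCO3 wash
Reagents that add atoms: bromine (compound 2), BrBr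
Why: Electrophilic anti-addition of bromine to the ring alkene through a bromonium ion, under neutral anhydrous conditions that leave both acetals intact; the two new C–Br stereocentres are set trans to each other, their relation to C2/C5 follows the cis/trans mixture of commercial 1, and none of this matters because all four stereocentres vanish in step 2.

Step 2
Reactants: 3 3,4-dibromo-2,5-dimethoxytetrahydrofuran; 4 1-methylpyrrole
Product: 7 5,6-dibromo-1-methylindole, via tetrahydrofuranyl pyrrole acetal 5 (not isolated), via dioxygenated tetrahydroindole 6 (not isolated)
Conditions: TfOH (20 mol %), HFIP/DCE (1:4), final 0.02 M, 3 and 4 (1:1) added together by syringe pump at 0 °C, then 55 °C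
Reagents that add atoms: none
Why: Proposed new method: acid ionises one acetal carbon of 3 (loss of MeOH) to a cyclic oxocarbenium ion, which the alpha carbon of 4, its most nucleophilic site, captures to form C7–C7a and give 5; endocyclic C–O cleavage at the second acetal carbon then opens the tetrahydrofuran to an open-chain methoxycarbenium ion, and the neighbouring beta carbon attacks it to form C3a–C4 and give 6. This single ring closure is a 6-exo-trig Friedel–Crafts cyclisation (enol-endo as seen from the pyrrole C=C), with the C=O+ bond outside the new carbocycle. In 6 the C7–OH and C4–OMe groups are both pyrrolyl-carbinyl leaving groups, so each ionises to a nitrogen-stabilised cation and the adjacent CHBr carbon gives up its proton; water and MeOH leave, both bromines end on the sp2 carbons C5 and C6, and no oxidant is needed because the C4 unit already has the oxidation level of the arene. The closest known reaction type is the acid-mediated benzannulation of pyrroles and indoles with 2,5-dimethoxytetrahydrofuran or 1,4-diketones; a C4 partner with two alpha-bromines, which retard ionisation, is untested, hence the strong acid in a cation-stabilising fluoroalcohol medium. No stereocentre survives: all four stereocentres of 3 are erased, so its diastereomers converge on 7, and the end-to-end symmetry of the C4 unit removes any question of orientation. The selectivity needed is alpha-then-adjacent-beta attack on one and the same pyrrole instead of 2,5-dialkylation, dipyrrolylmethane formation or a second annulation of 7; it is secured by the innate alpha preference, by the intramolecular six-membered closure under pseudo-high dilution, by the lower nucleophilicity of the dibrominated product, and by the reversibility of pyrrolyl-carbinyl bond formation in acid as against irreversible aromatisation.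

Step 3
Reactants: 7 5,6-dibromo-1-methylindole; 8 Eschenmoser's salt
Product: 10 5,6-dibromo-1-methylgramine, via dibromogramine hydroiodide 9 (not isolated)
Conditions: Eschenmoser's salt (1.3 equiv), MeCN, rt → 50 °C; then 1 M NaOH, CH2Cl2 extraction
Reagents that add atoms: Eschenmoser's salt (compound 8), C=[N+](C)C.[I-]
Why: Mannich aminomethylation with a preformed iminium salt: C3 is the enamine-type carbon of the indole and stays nucleophilic enough despite the two ring bromines, N1 is blocked by methyl, and the free base 10 is released from hydroiodide 9 in the basic work-up, which also removes iodide before the next oxidising reagent.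

Step 4
Reactants: 10 5,6-dibromo-1-methylgramine
Product: 13 2,5,6-tribromo-1-methylgramine, via dibromogramine trifluoroacetate 11 (not isolated), via tribromogramine trifluoroacetate 12 (not isolated)
Conditions: TFA (2.0 equiv), CH2Cl2, 0 °C; then NBS (1.05 equiv), 0 °C → rt, dark; aq. Na2SO3, 1 M NaOH
Reagents that add atoms: N-bromosuccinimide, BrN1C(=O)CCC1=O
Why: Electrophilic C2-bromination of a 3-substituted indole (Br+ adds at C3, migrates to C2 and H-2 is lost), in which prior protonation to 11 ties up the side-chain lone pair and so blocks N-bromination and retro-Mannich loss of the aminomethyl arm, while C5 and C6 are already occupied and the pyrrole ring remains the most electron-rich site.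

Step 5
Reactants: 13 2,5,6-tribromo-1-methylgramine
Product: 14 2,5,6-tribromo-1-methylgramine N-oxide (target)
Conditions: mCPBA (1.05 equiv), CH2Cl2, 0 °C; filtration through basic alumina (CH2Cl2/MeOH)
Reagents that add atoms: mCPBA, OOC(=O)c1cccc(Cl)c1
Why: Peracid N-oxidation of a tertiary amine: the sp3 nitrogen lone pair is far more nucleophilic towards mCPBA than the C2=C3 bond of an indole bearing three bromines, so one equivalent at 0 °C should stop at the amine oxide, and no stereocentre arises because the nitrogen bears two identical methyl groups.

## Compound list

1 | 2,5-dimethoxy-2,5-dihydrofuran (commercial cis/trans mixture) | COC1C=CC(OC)O1 | starting material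
2 | bromine | BrBr | starting material
3 | 3,4-dibromo-2,5-dimethoxytetrahydrofuran (3,4-trans, diastereomer mixture at C2/C5, drawn without descriptors) | COC1OC(OC)C(Br)C1Br | intermediate
4 | 1-methylpyrrole | Cn1cccc1 | starting material
5 | 2-(3,4-dibromo-5-methoxytetrahydrofuran-2-yl)-1-methylpyrrole (diastereomer mixture, not isolated) | COC1OC(c2cccn2C)C(Br)C1Br | intermediate
6 | 5,6-dibromo-4-methoxy-1-methyl-4,5,6,7-tetrahydroindol-7-ol (diastereomer mixture, not isolated) | COC1C(Br)C(Br)C(O)c2c1ccn2C | intermediate
7 | 5,6-dibromo-1-methylindole | Cn1ccc2cc(Br)c(Br)cc21 | intermediate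
8 | Eschenmoser's salt (N,N-dimethylmethyleneiminium iodide) | C=[N+](C)C.[I-] | starting material
9 | 5,6-dibromo-1-methylgramine hydroiodide (not isolated) | C[NH+](C)Cc1cn(C)c2cc(Br)c(Br)cc12.[I-] | intermediate
10 | 5,6-dibromo-1-methylgramine, i.e. 1-(5,6-dibromo-1-methylindol-3-yl)-N,N-dimethylmethanamine | CN(C)Cc1cn(C)c2cc(Br)c(Br)cc12 | intermediate
11 | 5,6-dibromo-1-methylgramine trifluoroacetate salt (not isolated) | C[NH+](C)Cc1cn(C)c2cc(Br)c(Br)cc12.[O-]C(=O)C(F)(F)F | intermediate
12 | 2,5,6-tribromo-1-methylgramine trifluoroacetate salt (not isolated) | C[NH+](C)Cc1c(Br)n(C)c2cc(Br)c(Br)cc12.[O-]C(=O)C(F)(F)F | intermediate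
13 | 2,5,6-tribromo-1-methylgramine | CN(C)Cc1c(Br)n(C)c2cc(Br)c(Br)cc12 | intermediate
14 | 2,5,6-tribromo-1-methylgramine N-oxide (achiral) | Cn1c(Br)c(C[N+](C)(C)[O-])c2cc(Br)c(Br)cc21 | target

## Step count and risks

Total step count: 5. Longest linear sequence: 5 (1 → 3 → 7 → 10 → 13 → 14).

**Step 2 (proposed new method).**
- The alpha-bromines may slow acetal ionisation so much that acid-induced oligomerisation of the pyrrole takes over.
- Other leaks are intermolecular capture of the pyrrolyl-carbinyl cations and a second annulation on the product.
- Bromine may also be lost, either by elimination of HBr or by transfer of Br+ from a beta-bromo cation to the electron-rich pyrrole.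
- The fallback gives up the pyrrole-based ring construction and uses known chemistry. It sets out from bromine 2, used with purchased methyl indole-3-carboxylate (COC(=O)c1c[nH]c2ccccc12) in AcOH at rt.
- The ester deactivates the pyrrole ring and sends both bromines to C5 and C6, giving methyl 5,6-dibromo-1H-indole-3-carboxylate F1.
- Saponification (NaOH, aq. MeOH, reflux, then HCl) gives 5,6-dibromo-1H-indole-3-carboxylic acid F2.
- Protodecarboxylation by heating in aqueous acid gives 5,6-dibromo-1H-indole F3.
- N-methylation (NaH, MeI, DMF, 0 °C) comes back to the route at 7.

**Step 4.**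
- With incomplete protonation, ipso attack at C3 may be followed by loss of the aminomethyl arm.
- Adventitious water may capture the C3-brominated cation and lead to oxidation at C2 instead of bromination.
- Substitution at C4 or C7 may compete.
- The fallback installs C2–Br through a lactam instead of by aromatic substitution. It sets out from 7.
- NBS (3 equiv) in aq. t-BuOH gives 3,3,5,6-tetrabromo-1-methylindolin-2-one F4.
- Zn in AcOH at rt removes only the geminal bromines to give 5,6-dibromo-1-methylindolin-2-one F5.
- Vilsmeier–Haack bromoformylation (POBr3, DMF, CHCl3, reflux) gives 2,5,6-tribromo-1-methylindole-3-carbaldehyde F6.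
- Reductive amination (Me2NH in THF, NaBH(OAc)3, DCE, 0 °C → rt) comes back to the route at 13.

**Step 3.**
- Aminomethylation of a ring deactivated by two bromines may be slow.
- On heating, the ammonium product may then alkylate unreacted indole, coupling two indole units through the CH2 group.
- The fallback replaces the Mannich step by formylation and reduction. It sets out from 7.
- Vilsmeier–Haack formylation (POCl3, DMF, 0 → 40 °C, aqueous NaOH work-up) gives 5,6-dibromo-1-methylindole-3-carbaldehyde F7.
- Reductive amination (Me2NH in THF, NaBH(OAc)3, DCE, rt) comes back to the route at 10.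

## Further compounds

F1 | step 2 | methyl 5,6-dibromo-1H-indole-3-carboxylate | COC(=O)c1c[nH]c2cc(Br)c(Br)cc12
F2 | step 2 | 5,6-dibromo-1H-indole-3-carboxylic acid | OC(=O)c1c[nH]c2cc(Br)c(Br)cc12
F3 | step 2 | 5,6-dibromo-1H-indole | Brc1cc2cc[nH]c2cc1Br
F4 | step 4 | 3,3,5,6-tetrabromo-1-methylindolin-2-one | CN1C(=O)C(Br)(Br)c2cc(Br)c(Br)cc21
F5 | step 4 | 5,6-dibromo-1-methylindolin-2-one | CN1C(=O)Cc2cc(Br)c(Br)cc21
F6 | step 4 | 2,5,6-tribromo-1-methylindole-3-carbaldehyde | Cn1c(Br)c(C=O)c2cc(Br)c(Br)cc21
F7 | step 3 | 5,6-dibromo-1-methylindole-3-carbaldehyde | Cn1cc(C=O)c2cc(Br)c(Br)cc21
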